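Assumption: the target SMILES is taken literally (ring carbons C8 and C11 are cis on the CH2OH-bearing alkene). Ring locants used below: C1 quaternary carbon, C2=C3 alkene, C4 ester carbon, C5/C6 oxirane, C9=C10 alkene, C11 ring CH2. Ligand enantiomers are those expected to give the stated configuration and would be swapped for their antipodes if induction ran the other way.

**Retrosynthetic overview**
1. 28 ⇐ 27 (desilylation) ⇐ 25 + senecioic acid: the C4–O ester bond is made with inversion (Mitsunobu) on the erythro epoxy alcohol.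
2. 25 ⇐ acyclic ynal 21: one-flask alkenylzinc ring closure (C3–C4) and alkoxide-directed epoxidation (C5–O, C6–O). The eleven-membered carbocycle forms first, then the oxirane.
3. 21 ⇐ aldehyde 11 + phosphonate 17 (Horner–Wadsworth–Emmons, C9=C10 with C8/C11 cis).
4. 11 ⇐ geraniol: copper-catalysed SN2' alkynylation (quaternary C1), Shi epoxidation then epoxide-to-allylic-alcohol isomerisation (side-chain carbinol through a transient oxirane), hydroboration–oxidation.
5. 17 ⇐ triethyl phosphonoacetate + acrolein + a formyl-stabilised ylide.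

**Route**

Step 1
Reactants: 1 geraniol
Product: 2 (2E)-3,7-dimethylocta-2,6-dien-1-yl diethyl phosphate
Conditions: (EtO)2P(O)Cl, pyridine, CH2Cl2, 0 °C to rt
Reagents that add atoms: diethyl chlorophosphate (CCOP(=O)(Cl)OCC)
Why: O-phosphorylation of the primary allylic alcohol installs the leaving group for the SN2' step; no stereocentre is involved.

Step 2
Reactants: 2 (2E)-3,7-dimethylocta-2,6-dien-1-yl diethyl phosphate; 3 trimethylsilylacetylene
Product: 5 (3R)-3-ethenyl-3,7-dimethyl-1-(trimethylsilyl)oct-6-en-1-yne, via alkynylalane 4 (not isolated)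
Conditions: 3, iBu2AlH, Et3N (5 mol%), hexanes, 55 °C; then 2, CuCl2·2H2O (5 mol%), chiral sulfonate-bearing imidazolinium salt (NHC precursor, 5.5 mol%), THF, -15 °C
Reagents that add atoms: none
Why: NHC–copper-catalysed enantioselective allylic substitution (SN2') with an alkynylaluminium reagent; the chiral carbene–copper complex delivers the alkynyl group to one face of the trisubstituted alkene, which sets the quaternary centre (R) and releases the vinyl group.

Step 3
Reactants: 5 (3R)-3-ethenyl-3,7-dimethyl-1-(trimethylsilyl)oct-6-en-1-yne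
Product: 6 (3R)-5-[(2R)-3,3-dimethyloxiran-2-yl]-3-ethenyl-3-methyl-1-(trimethylsilyl)pent-1-yne
Conditions: Shi ketone (D-fructose-derived, 30 mol%), KHSO5 (Oxone), K2CO3, Bu4NHSO4, MeCN/CH2(OMe)2/aq. buffer pH 10.5, 0 °C
Reagents that add atoms: potassium peroxymonosulfate ([K+].[O-]S(=O)(=O)OO)
Why: Shi asymmetric epoxidation; the chiral dioxirane attacks only the electron-rich trisubstituted alkene through a spiro transition state and gives the (R)-oxirane, while the vinyl group and silylalkyne are far less reactive.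

Step 4
Reactants: 6 (3R)-5-[(2R)-3,3-dimethyloxiran-2-yl]-3-ethenyl-3-methyl-1-(trimethylsilyl)pent-1-yne
Product: 9 (3R)-3-{2-[(2R)-3,3-dimethyloxiran-2-yl]ethyl}-3-methylpent-4-yn-1-ol, via B-alkyl-9-BBN adduct 7 (not isolated), via silylalkynol 8 (not isolated)
Conditions: 9-BBN, THF, 0 °C to rt; then NaOH, H2O2, 0 °C; then K2CO3, MeOH, rt
Reagents that add atoms: hydrogen peroxide (OO)
Why: anti-Markovnikov hydroboration–oxidation of the terminal vinyl group (9-BBN reacts with it much faster than with the silylalkyne), followed by basic methanolysis of the C–Si bond; no stereocentre is affected.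

Step 5
Reactants: 9 (3R)-3-{2-[(2R)-3,3-dimethyloxiran-2-yl]ethyl}-3-methylpent-4-yn-1-ol
Product: 10 (3R,6R)-3-ethynyl-3,7-dimethyloct-7-ene-1,6-diol
Conditions: LiTMP, Et2AlCl (gives Et2Al(TMP), 4 equiv), PhMe, 0 °C
Reagents that add atoms: none
Why: aluminium-amide-induced epoxide-to-allylic-alcohol isomerisation; syn β-elimination removes a proton from a methyl group of the gem-dimethyl oxirane carbon, and the secondary C–O bond is untouched, so the carbinol keeps the (R) configuration.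

Step 6
Reactants: 10 (3R,6R)-3-ethynyl-3,7-dimethyloct-7-ene-1,6-diol
Product: 11 (3R,6R)-3-ethynyl-6-hydroxy-3,7-dimethyloct-7-enal
Conditions: TEMPO (10 mol%), PhI(OAc)2, CH2Cl2, rt
Reagents that add atoms: none
Why: oxoammonium (TEMPO) oxidation is selective for the primary alcohol over the hindered secondary allylic alcohol.

Step 7
Reactants: 12 triethyl phosphonoacetate; 13 acrolein
Product: 14 ethyl 2-(diethoxyphosphoryl)-5-oxopentanoate (racemic)
Conditions: NaOEt (10 mol%), EtOH, -10 °C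
Reagents that add atoms: none
Why: base-catalysed Michael addition of the phosphonoacetate carbanion to acrolein; the stereocentre formed is lost later.

Step 8
Reactants: 14 ethyl 2-(diethoxyphosphoryl)-5-oxopentanoate; 15 2-(triphenylphosphoranylidene)propanal
Product: 16 ethyl (5E)-2-(diethoxyphosphoryl)-6-methyl-7-oxohept-5-enoate (racemic)
Conditions: PhMe, 80 °C
Reagents that add atoms: none
Why: Wittig olefination with a formyl-stabilised ylide gives the (E)-2-methyl enal (C5=C6 geometry); the weakly basic ylide leaves the phosphonoacetate alone.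

Step 9
Reactants: 16 ethyl (5E)-2-(diethoxyphosphoryl)-6-methyl-7-oxohept-5-enoate
Product: 17 ethyl (5E)-2-(diethoxyphosphoryl)-7,7-dimethoxy-6-methylhept-5-enoate (racemic)
Conditions: HC(OMe)3, MeOH, PPTS (cat.), rt
Reagents that add atoms: trimethyl orthoformate (COC(OC)OC)
Why: acid-catalysed acetalisation masks the enal so that the next olefination touches only aldehyde 11.

Step 10
Reactants: 11 (3R,6R)-3-ethynyl-6-hydroxy-3,7-dimethyloct-7-enal; 17 ethyl (5E)-2-(diethoxyphosphoryl)-7,7-dimethoxy-6-methylhept-5-enoate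
Product: 18 ethyl (2E,5R,8R)-2-[(3E)-5,5-dimethoxy-4-methylpent-3-en-1-yl]-5-ethynyl-8-hydroxy-5,9-dimethyldeca-2,9-dienoate
Conditions: 17, NaH, THF, 0 °C; then 11, 0 °C to rt
Reagents that add atoms: none
Why: Horner–Wadsworth–Emmons olefination with an α-alkyl phosphonoacetate gives mainly the (E)-enoate, which places C8 and C11 cis as the target requires; the minor (Z)-isomer is removed by chromatography.

Step 11
Reactants: 18 ethyl (2E,5R,8R)-2-[(3E)-5,5-dimethoxy-4-methylpent-3-en-1-yl]-5-ethynyl-8-hydroxy-5,9-dimethyldeca-2,9-dienoate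
Product: 19 (2E,5R,8R)-2-[(3E)-5,5-dimethoxy-4-methylpent-3-en-1-yl]-5-ethynyl-5,9-dimethyldeca-2,9-diene-1,8-diol
Conditions: iBu2AlH (4 equiv), CH2Cl2, -78 °C
Reagents that add atoms: none
Why: 1,2-reduction of the enoate to the allylic alcohol; acetal, alkyne and alkenes are inert at -78 °C.

Step 12
Reactants: 19 (2E,5R,8R)-2-[(3E)-5,5-dimethoxy-4-methylpent-3-en-1-yl]-5-ethynyl-5,9-dimethyldeca-2,9-diene-1,8-diol
Product: 20 (2E,5R,8R)-1,8-bis[(tert-butyldimethylsilyl)oxy]-2-[(3E)-5,5-dimethoxy-4-methylpent-3-en-1-yl]-5-ethynyl-5,9-dimethyldeca-2,9-diene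
Conditions: TBSCl, imidazole, DMAP (cat.), DMF, rt
Reagents that add atoms: tert-butyldimethylsilyl chloride (CC(C)(C)[Si](C)(C)Cl)
Why: one silylation masks both allylic hydroxyl groups, so that only the C4 hydroxyl formed later can direct epoxidation and undergo esterification.

Step 13
Reactants: 20 (2E,5R,8R)-1,8-bis[(tert-butyldimethylsilyl)oxy]-2-[(3E)-5,5-dimethoxy-4-methylpent-3-en-1-yl]-5-ethynyl-5,9-dimethyldeca-2,9-diene
Product: 21 (2E,6E,9R,12R)-12-[(tert-butyldimethylsilyl)oxy]-6-{[(tert-butyldimethylsilyl)oxy]methyl}-9-ethynyl-2,9,13-trimethyltetradeca-2,6,13-trienal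
Conditions: PPTS (cat.), acetone/H2O, rt
Reagents that add atoms: water (O)
Why: α,β-unsaturated dimethyl acetals hydrolyse under very mild acid, which the silyl ethers survive.

Step 14
Reactants: 21 (2E,6E,9R,12R)-12-[(tert-butyldimethylsilyl)oxy]-6-{[(tert-butyldimethylsilyl)oxy]methyl}-9-ethynyl-2,9,13-trimethyltetradeca-2,6,13-trienal
Product: 25 (1R,2R,3E,5R,7E,11R)-5-{(3R)-3-[(tert-butyldimethylsilyl)oxy]-4-methylpent-4-en-1-yl}-8-{[(tert-butyldimethylsilyl)oxy]methyl}-1,5-dimethyl-12-oxabicyclo[9.1.0]dodeca-3,7-dien-2-ol, via alkenylborane 22 (not isolated), via alkenylzinc 23 (not isolated), via zinc alkoxide 24 (not isolated)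
Conditions: Cy2BH (from BH3·SMe2 and cyclohexene), PhMe, 0 °C; slow addition to Et2Zn, (+)-MIB (10 mol%), PhMe, 0 °C, 5 mM; then Ti(OiPr)4 (20 mol%), t-BuOOH, -20 to 0 °C
Reagents that add atoms: tert-butyl hydroperoxide (CC(C)(C)OO)
Why: Proposed new method: a macrocyclising alkenylzinc–enal addition run in tandem with alkoxide-directed epoxidation; hydroboration of the terminal alkyne and boron-to-zinc exchange give an (E)-alkenyl(ethyl)zinc, which adds through the (+)-MIB–zinc chelate to the Re face of the enal carbonyl (ring closure at C3–C4, 4R), and the resulting zinc alkoxide, relayed to Ti(OiPr)4/t-BuOOH, delivers oxygen to the more nucleophilic 2-methyl-substituted C5=C6 alkene in the A(1,2)-minimised conformer (erythro oxirane), while the disubstituted C2=C3 alkene and the silyl-masked allylic ethers are not directed; the closest known reaction types are the amino-alcohol-catalysed alkenylzinc macrocyclisation of ω-alkynyl aldehydes and the intermolecular tandem asymmetric alkenylation of enals/directed epoxidation.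

Step 15
Reactants: 25 (1R,2R,3E,5R,7E,11R)-5-{(3R)-3-[(tert-butyldimethylsilyl)oxy]-4-methylpent-4-en-1-yl}-8-{[(tert-butyldimethylsilyl)oxy]methyl}-1,5-dimethyl-12-oxabicyclo[9.1.0]dodeca-3,7-dien-2-ol; 26 3-methylbut-2-enoic acid
Product: 27 (1S,2S,3E,5R,7E,11R)-5-{(3R)-3-[(tert-butyldimethylsilyl)oxy]-4-methylpent-4-en-1-yl}-8-{[(tert-butyldimethylsilyl)oxy]methyl}-1,5-dimethyl-12-oxabicyclo[9.1.0]dodeca-3,7-dien-2-yl 3-methylbut-2-enoate
Conditions: 26, PPh3, DIAD, PhMe, 0 °C to rt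
Reagents that add atoms: none
Why: Mitsunobu esterification; the carboxylate displaces the alkoxyphosphonium group by SN2 at the allylic C4, forming the C–O ester bond with inversion (4R to 4S, erythro to the threo arrangement of the target); the descriptor of the oxirane methyl carbon changes from R to S only because of ligand priorities.

Step 16
Reactants: 27 (1S,2S,3E,5R,7E,11R)-5-{(3R)-3-[(tert-butyldimethylsilyl)oxy]-4-methylpent-4-en-1-yl}-8-{[(tert-butyldimethylsilyl)oxy]methyl}-1,5-dimethyl-12-oxabicyclo[9.1.0]dodeca-3,7-dien-2-yl 3-methylbut-2-enoate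
Product: 28 (1S,2S,3E,5R,7E,11R)-8-(hydroxymethyl)-5-[(3R)-3-hydroxy-4-methylpent-4-en-1-yl]-1,5-dimethyl-12-oxabicyclo[9.1.0]dodeca-3,7-dien-2-yl 3-methylbut-2-enoate (CNP0309478.1)
Conditions: Bu4NF, AcOH, THF, 0 °C to rt
Reagents that add atoms: none
Why: buffered fluoride desilylation frees both allylic alcohols without touching the ester or the oxirane.

**Compound list**

1 | geraniol, (2E)-3,7-dimethylocta-2,6-dien-1-ol | CC(C)=CCC/C(C)=C/CO | starting material
2 | (2E)-3,7-dimethylocta-2,6-dien-1-yl diethyl phosphate | CC(C)=CCC/C(C)=C/COP(=O)(OCC)OCC | intermediate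
3 | trimethylsilylacetylene | C#C[Si](C)(C)C | starting material
4 | diisobutyl[(trimethylsilyl)ethynyl]alane | CC(C)C[Al](CC(C)C)C#C[Si](C)(C)C | intermediate
5 | (3R)-3-ethenyl-3,7-dimethyl-1-(trimethylsilyl)oct-6-en-1-yne | CC(C)=CCC[C@@](C=C)(C)C#C[Si](C)(C)C | intermediate
6 | (3R)-5-[(2R)-3,3-dimethyloxiran-2-yl]-3-ethenyl-3-methyl-1-(trimethylsilyl)pent-1-yne | CC1(C)[C@H](O1)CC[C@@](C=C)(C)C#C[Si](C)(C)C | intermediate
7 | 9-BBN adduct of 6, boron on the terminal carbon of the former vinyl group, stereocentres arranged as in 6 | CC1(C)[C@H](O1)CC[C@@](CCB2C3CCCC2CCC3)(C)C#C[Si](C)(C)C | intermediate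
8 | (3R)-3-{2-[(2R)-3,3-dimethyloxiran-2-yl]ethyl}-3-methyl-5-(trimethylsilyl)pent-4-yn-1-ol | CC1(C)[C@H](O1)CC[C@@](CCO)(C)C#C[Si](C)(C)C | intermediate
9 | (3R)-3-{2-[(2R)-3,3-dimethyloxiran-2-yl]ethyl}-3-methylpent-4-yn-1-ol | CC1(C)[C@H](O1)CC[C@@](CCO)(C)C#C | intermediate
10 | (3R,6R)-3-ethynyl-3,7-dimethyloct-7-ene-1,6-diol | C=C(C)[C@H](O)CC[C@@](CCO)(C)C#C | intermediate
11 | (3R,6R)-3-ethynyl-6-hydroxy-3,7-dimethyloct-7-enal | C=C(C)[C@H](O)CC[C@@](CC=O)(C)C#C | intermediate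
12 | triethyl phosphonoacetate | CCOC(=O)CP(=O)(OCC)OCC | starting material
13 | acrolein | C=CC=O | starting material
14 | ethyl 2-(diethoxyphosphoryl)-5-oxopentanoate (racemic) | CCOC(=O)C(CCC=O)P(=O)(OCC)OCC | intermediate
15 | 2-(triphenylphosphoranylidene)propanal | CC(C=O)=P(c1ccccc1)(c1ccccc1)c1ccccc1 | starting material
16 | ethyl (5E)-2-(diethoxyphosphoryl)-6-methyl-7-oxohept-5-enoate (racemic) | CCOC(=O)C(CC/C=C(\C)C=O)P(=O)(OCC)OCC | intermediate
17 | ethyl (5E)-2-(diethoxyphosphoryl)-7,7-dimethoxy-6-methylhept-5-enoate (racemic) | CCOC(=O)C(CC/C=C(\C)C(OC)OC)P(=O)(OCC)OCC | intermediate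
18 | ethyl (2E,5R,8R)-2-[(3E)-5,5-dimethoxy-4-methylpent-3-en-1-yl]-5-ethynyl-8-hydroxy-5,9-dimethyldeca-2,9-dienoate | C=C(C)[C@H](O)CC[C@@](C/C=C(\CC/C=C(\C)C(OC)OC)C(=O)OCC)(C)C#C | intermediate
19 | (2E,5R,8R)-2-[(3E)-5,5-dimethoxy-4-methylpent-3-en-1-yl]-5-ethynyl-5,9-dimethyldeca-2,9-diene-1,8-diol | C=C(C)[C@H](O)CC[C@@](C/C=C(\CC/C=C(\C)C(OC)OC)CO)(C)C#C | intermediate
20 | (2E,5R,8R)-1,8-bis[(tert-butyldimethylsilyl)oxy]-2-[(3E)-5,5-dimethoxy-4-methylpent-3-en-1-yl]-5-ethynyl-5,9-dimethyldeca-2,9-diene | C=C(C)[C@H](O[Si](C)(C)C(C)(C)C)CC[C@@](C/C=C(\CC/C=C(\C)C(OC)OC)CO[Si](C)(C)C(C)(C)C)(C)C#C | intermediate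
21 | (2E,6E,9R,12R)-12-[(tert-butyldimethylsilyl)oxy]-6-{[(tert-butyldimethylsilyl)oxy]methyl}-9-ethynyl-2,9,13-trimethyltetradeca-2,6,13-trienal | C=C(C)[C@H](O[Si](C)(C)C(C)(C)C)CC[C@@](C/C=C(\CC/C=C(\C)C=O)CO[Si](C)(C)C(C)(C)C)(C)C#C | intermediate
22 | (E)-alkenyl(dicyclohexyl)borane from 21, boron on the former terminal alkyne carbon | C=C(C)[C@H](O[Si](C)(C)C(C)(C)C)CC[C@@](C/C=C(\CC/C=C(\C)C=O)CO[Si](C)(C)C(C)(C)C)(C)/C=C/B(C1CCCCC1)C1CCCCC1 | intermediate
23 | (E)-alkenyl(ethyl)zinc from 22 | C=C(C)[C@H](O[Si](C)(C)C(C)(C)C)CC[C@@](C/C=C(\CC/C=C(\C)C=O)CO[Si](C)(C)C(C)(C)C)(C)/C=C/[Zn]CC | intermediate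
24 | ethylzinc alkoxide of the (4R)-configured eleven-membered dienol (E-C2=C3, E-C5=C6, C8/C11 cis at C9=C10) | C=C(C)[C@H](O[Si](C)(C)C(C)(C)C)CC[C@@]1(C)/C=C/[C@@H](O[Zn]CC)/C(C)=C/CC/C(CO[Si](C)(C)C(C)(C)C)=C\C1 | intermediate
25 | (1R,2R,3E,5R,7E,11R)-5-{(3R)-3-[(tert-butyldimethylsilyl)oxy]-4-methylpent-4-en-1-yl}-8-{[(tert-butyldimethylsilyl)oxy]methyl}-1,5-dimethyl-12-oxabicyclo[9.1.0]dodeca-3,7-dien-2-ol | C=C(C)[C@H](O[Si](C)(C)C(C)(C)C)CC[C@@]1(C)/C=C/[C@@H](O)[C@@]2(C)O[C@@H]2CC/C(CO[Si](C)(C)C(C)(C)C)=C\C1 | intermediate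
26 | 3-methylbut-2-enoic acid (senecioic acid) | CC(C)=CC(=O)O | starting material
27 | (1S,2S,3E,5R,7E,11R)-5-{(3R)-3-[(tert-butyldimethylsilyl)oxy]-4-methylpent-4-en-1-yl}-8-{[(tert-butyldimethylsilyl)oxy]methyl}-1,5-dimethyl-12-oxabicyclo[9.1.0]dodeca-3,7-dien-2-yl 3-methylbut-2-enoate | C=C(C)[C@H](O[Si](C)(C)C(C)(C)C)CC[C@@]1(C)/C=C/[C@H](OC(=O)C=C(C)C)[C@@]2(C)O[C@@H]2CC/C(CO[Si](C)(C)C(C)(C)C)=C\C1 | intermediate
28 | (1S,2S,3E,5R,7E,11R)-8-(hydroxymethyl)-5-[(3R)-3-hydroxy-4-methylpent-4-en-1-yl]-1,5-dimethyl-12-oxabicyclo[9.1.0]dodeca-3,7-dien-2-yl 3-methylbut-2-enoate | C=C(C)[C@H](O)CC[C@@]1(C)/C=C/[C@H](OC(=O)C=C(C)C)[C@@]2(C)O[C@@H]2CC/C(CO)=C\C1 | target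

**Step count**
Total: 16 steps. Longest linear sequence: 13 steps (steps 1–6, then 10–16); the phosphonate branch is steps 7–9.

**Three steps most likely to fail**

Step 14 (the proposed new method). The eleven-membered ring closure may be slow against oligomerisation, and the tandem oxidation has to tolerate the boron by-products. The known-chemistry fallback sets out from 20. Hydrozirconation–iodination (Cp2ZrHCl, THF; then I2) gives the (E)-vinyl iodide acetal F1. Mild hydrolysis (PPTS, wet acetone) gives the iodo enal F2. Nozaki–Hiyama–Kishi macrocyclisation (CrCl2, NiCl2 cat., DMSO/THF, high dilution) gives the macrocyclic dienol as a mixture of C4 epimers F3. Titanium–tartrate epoxidation under kinetic-resolution conditions (Ti(OiPr)4, D-(-)-diisopropyl tartrate, t-BuOOH, 4 Å sieves, CH2Cl2, -20 °C) epoxidises only the matched (4R)-epimer and so returns to the route at 25; the slow (4S)-epimer is separated.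

Step 15. SN2 at a hindered allylic carbinol next to a fully substituted oxirane carbon, with a weakly acidic enoic acid, may be sluggish or give elimination. The fallback sets out from 25. Sulfonylation (Ms2O, Et3N, CH2Cl2, -20 °C) gives the C4 mesylate F4. Displacement with caesium 3-methylbut-2-enoate (from 26 and Cs2CO3; 18-crown-6, toluene, 40 °C) proceeds with inversion and returns to the route at 27.

Step 2. Enantioselectivity for a methyl/alkyl-substituted allylic phosphate with the silylalkynyl reagent may be insufficient. The fallback sets out from 1. Sharpless asymmetric epoxidation (Ti(OiPr)4, L-(+)-diethyl tartrate, t-BuOOH, 4 Å sieves, CH2Cl2, -20 °C) gives (2S,3S)-2,3-epoxygeraniol F5. Alkoxide-directed opening at the tertiary carbon C3 with inversion by Et2AlC≡CSiMe3 (from 3, n-BuLi and Et2AlCl; toluene, 0 °C) gives the quaternary alkynyl diol F6. Garegg–Samuelsson deoxygenation of the 1,2-diol (I2, PPh3, imidazole, toluene, 80 °C) gives the vinyl group and returns to the route at 5.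

**Further compounds**

F1 | step 14 | (E)-vinyl iodide from 20 (iodine on the former terminal alkyne carbon, acetal intact) | C=C(C)[C@H](O[Si](C)(C)C(C)(C)C)CC[C@@](C/C=C(\CC/C=C(\C)C(OC)OC)CO[Si](C)(C)C(C)(C)C)(C)/C=C/I
F2 | step 14 | iodo enal, the aldehyde corresponding to F1 | C=C(C)[C@H](O[Si](C)(C)C(C)(C)C)CC[C@@](C/C=C(\CC/C=C(\C)C=O)CO[Si](C)(C)C(C)(C)C)(C)/C=C/I
F3 | step 14 | macrocyclic dienol, mixture of C4 epimers | C=C(C)[C@H](O[Si](C)(C)C(C)(C)C)CC[C@@]1(C)/C=C/C(O)/C(C)=C/CC/C(CO[Si](C)(C)C(C)(C)C)=C\C1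
F4 | step 15 | C4 methanesulfonate of 25 | C=C(C)[C@H](O[Si](C)(C)C(C)(C)C)CC[C@@]1(C)/C=C/[C@@H](OS(C)(=O)=O)[C@@]2(C)O[C@@H]2CC/C(CO[Si](C)(C)C(C)(C)C)=C\C1
F5 | step 2 | [(2S,3S)-3-methyl-3-(4-methylpent-3-en-1-yl)oxiran-2-yl]methanol | CC(C)=CCC[C@]1(C)O[C@H]1CO
F6 | step 2 | (2R,3S)-3-methyl-3-(4-methylpent-3-en-1-yl)-5-(trimethylsilyl)pent-4-yne-1,2-diol | CC(C)=CCC[C@@]([C@@H](O)CO)(C)C#C[Si](C)(C)C
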